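The chromanone ring (O-1, C-2, C-3, C-4, C-4a, C-8a) hides a vicinal triketone. Phenol O-1 can rest on C-3, giving a five-membered benzofuranone hemiketal, or on C-2, and the 4-hydroxyphenyl group on C-2 permits quinone methide formation. Everything rests on cutting C-2–C-8'' and C-3–O-7''. In one operation a chiral phosphoric acid expands a racemic 2-aroyl-2-hydroxybenzofuranone to the six-membered ring, dehydrates it to an achiral quinone methide and annulates a 7-hydroxy kaempferol derivative across C-2/C-3. This closes two rings and sets both stereocentres stereoconvergently. The benzofuranone comes from an aurone, the nucleophile from kaempferol.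

Key step: step 8

Remark on locants: flavonoid numbering is used. Unprimed and ' locants belong to the chromanone half and its 4-hydroxyphenyl ring, '' and ''' to the flavonol half and its aryl ring. In this numbering the target is (2R,3S), cis-fused.
Assumption: the sense of induction of TRIP cannot be derived with certainty. Whichever enantiomer favours the (2R,3S) series is used.

Step 1
Reactants: 1 kaempferol
Product: 2 3,7,4'-tris-O-(benzyloxycarbonyl)kaempferol (5-OH free)
Conditions: CbzCl (3.2 equiv), Et3N, THF, 0 °C to rt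
Reagents that add atoms: benzyl chloroformate, O=C(Cl)OCc1ccccc1
Why: O-acylation with a chloroformate takes the three free hydroxyls at C-3, C-7 and C-4', while the 5-OH, locked in a hydrogen bond to the C-4 carbonyl, should stay untouched; no stereocentre is formed.

Step 2
Reactants: 2 3,7,4'-tris-O-(benzyloxycarbonyl)kaempferol
Product: 3 5-O-benzyl-3,7,4'-tris-O-(benzyloxycarbonyl)kaempferol
Conditions: BnOH, PPh3, DIAD, THF, 0 °C to rt
Reagents that add atoms: benzyl alcohol, OCc1ccccc1
Why: Mitsunobu etherification alkylates the only remaining, chelated phenol under neutral conditions that spare the base-labile aryl carbonates, a reaction type established for 5-O-alkylation of O-acylated flavonoids.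

Step 3
Reactants: 3 5-O-benzyl-3,7,4'-tris-O-(benzyloxycarbonyl)kaempferol
Product: 4 5-O-benzyl-3,4'-bis-O-(benzyloxycarbonyl)kaempferol (7-OH free)
Conditions: PhSH, imidazole (cat.), NMP, 0 °C to rt
Reagents that add atoms: none
Why: Chemoselective thiolysis removes the most activated acyl group, because the 7-phenoxide (para to the C-4 carbonyl through C-4a) is the best leaving group, as known for 7-O-deacylation of peracylated flavonoids.

Step 4
Reactants: 5 4,6-dihydroxybenzofuran-3(2H)-one
Product: 6 4,6-bis(benzyloxy)benzofuran-3(2H)-one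
Conditions: BnBr, K2CO3, DMF, 50 °C
Reagents that add atoms: benzyl bromide, BrCc1ccccc1
Why: Williamson ether synthesis on both phenoxides, the standard O-alkylation of this benzofuranone on the way to aurones; no stereocentre is formed.

Step 5
Reactants: 6 4,6-bis(benzyloxy)benzofuran-3(2H)-one; 7 4-hydroxybenzaldehyde
Product: 8 (Z)-4,6-bis(benzyloxy)-2-(4-hydroxybenzylidene)benzofuran-3(2H)-one (aurone)
Conditions: HCl (cat.), AcOH, rt
Reagents that add atoms: none
Why: Acid-catalysed aldol condensation at the active C-2 methylene gives the aurone, and the reversible dehydration should deliver the thermodynamically preferred Z alkene.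

Step 6
Reactants: 8 (Z)-aurone
Product: 9 4,6-bis(benzyloxy)-2-hydroxy-2-[hydroxy(4-hydroxyphenyl)methyl]benzofuran-3(2H)-one (racemic, hemiketal epimers)
Conditions: OsO4 (cat.), NMO, acetone–H2O, rt
Reagents that add atoms: N-methylmorpholine N-oxide, C[N+]1([O-])CCOCC1; water, O
Why: Catalytic osmium tetroxide syn-dihydroxylation of the trisubstituted double bond, made electron-rich by O-1 and the 4-hydroxyphenyl group; both new stereocentres are racemic and are erased or become labile in steps 7 and 8, so no control is needed.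

Step 7
Reactants: 9 aurone diol
Product: 10 4,6-bis(benzyloxy)-2-hydroxy-2-(4-hydroxybenzoyl)benzofuran-3(2H)-one (racemic)
Conditions: DDQ, 1,4-dioxane, rt
Reagents that add atoms: none
Why: DDQ dehydrogenation of a 4-hydroxybenzylic alcohol (hydride abstraction para to the phenol) gives the 4-hydroxyaryl ketone and spares the benzyl ethers, and the five-ring hemiketal should be the resting tautomer because it masks the most electrophilic central carbonyl and keeps both flanking ketones conjugated; its one stereocentre is racemic and labile.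

Step 8
Reactants: 10 racemic 2-aroyl-2-hydroxybenzofuranone; 4 5-O-benzyl-3,4'-bis-O-(benzyloxycarbonyl)kaempferol
Product: 15 (2R,3S)-protected biflavonoid (5,7,5''-tri-O-benzyl 3'',4'''-bis-O-benzyloxycarbonyl; 3-OH and 4'-OH free), via open triketone 11 (not isolated), via six-ring hemiketal 12 (not isolated), via quinone methide 13 (not isolated), via C-2 adduct dione 14 (not isolated)
Conditions: TRIP [3,3'-bis(2,4,6-triisopropylphenyl)-BINOL hydrogen phosphate] (10 mol %, enantiomer giving the (2R,3S) product), toluene–CH2Cl2, 30 °C, slow addition of 10 to 4 (1.3 equiv)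
Reagents that add atoms: none
Why: Proposed new method: the acid opens racemic hemiketal 10 to triketone 11, phenol O-1 recloses 6-exo-trig on the aroyl carbonyl to give 12, so that the former exocyclic carbon is inserted between O-1 and the old hemiketal carbon and the five-membered ring becomes the six-membered one, and loss of water from 12, pushed by O-1 and the free 4'-OH, gives the achiral quinone methide 13. C-8'' of 4 adds to C-2 of 13 in a rearomatising 1,6-addition to give 14, whose 7''-OH closes the dihydrofuran ring 5-exo-trig on the C-3 ketone. The closest known reaction types are the ring–chain equilibrium between 2-aroyl-2-hydroxybenzofuran-3(2H)-ones and 2-hydroxyflavan-3,4-diones, and the chiral-phosphoric-acid-catalysed enantioconvergent 1,6-addition or (3+2) annulation of phenols and naphthols with p-quinone methides formed in situ from racemic tertiary 4-hydroxybenzylic alcohols. C-2 is controlled by the catalyst, which binds the quinone methide oxygen through P–OH and the 7''-OH through P=O and leaves one face of planar C-2 open, so both enantiomers and all tautomers of 10 are funnelled through 13 into (2R), while C-3 follows as (3S) because the five-membered ring can only be cis-fused and the hemiketal equilibrates. Attack at C-2 rather than at the C-3 carbonyl relies on rearomatisation of the 4-hydroxyphenyl ring and on C-3 resting as hemiketal or hydrate, C-8'' over C-6'' is secured by the 5''-O-benzyl group flanking C-6'', cross- over self-coupling by the absence of a free OH on the benzyloxy ring of 10 and its slow addition, and redox exchange between the partners is blocked by the 3''-O-carbonate. The new C–C bond makes C-2 quaternary, so the six-membered ring can no longer contract and the tautomer equilibrium is drained towards 15.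

Step 9
Reactants: 15 protected biflavonoid
Product: 16 target, (2R,3S)
Conditions: H2 (1 atm), 10% Pd/C, THF–EtOAc, rt
Reagents that add atoms: none
Why: Heterogeneous hydrogenolysis cleaves the three benzyl ethers and, with loss of CO2, the two benzyl carbonates under neutral conditions, while the fully substituted C-2–O-1 bond is shielded from the catalyst surface and neither C-2 nor the cis-locked hemiketal C-3 can epimerise without acid or base.

Compound list
1 | kaempferol | O=c1c(O)c(-c2ccc(O)cc2)oc2cc(O)cc(O)c12 | starting material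
2 | 3,7,4'-tris-O-(benzyloxycarbonyl)kaempferol | O=c1c(OC(=O)OCc2ccccc2)c(-c2ccc(OC(=O)OCc3ccccc3)cc2)oc2cc(OC(=O)OCc3ccccc3)cc(O)c12 | intermediate
3 | 5-O-benzyl-3,7,4'-tris-O-(benzyloxycarbonyl)kaempferol | O=c1c(OC(=O)OCc2ccccc2)c(-c2ccc(OC(=O)OCc3ccccc3)cc2)oc2cc(OC(=O)OCc3ccccc3)cc(OCc3ccccc3)c12 | intermediate
4 | 5-O-benzyl-3,4'-bis-O-(benzyloxycarbonyl)kaempferol (7-OH free) | O=c1c(OC(=O)OCc2ccccc2)c(-c2ccc(OC(=O)OCc3ccccc3)cc2)oc2cc(O)cc(OCc3ccccc3)c12 | intermediate
5 | 4,6-dihydroxybenzofuran-3(2H)-one | O=C1COc2cc(O)cc(O)c12 | starting material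
6 | 4,6-bis(benzyloxy)benzofuran-3(2H)-one | O=C1COc2cc(OCc3ccccc3)cc(OCc3ccccc3)c12 | intermediate
7 | 4-hydroxybenzaldehyde | O=Cc1ccc(O)cc1 | starting material
8 | (Z)-4,6-bis(benzyloxy)-2-(4-hydroxybenzylidene)benzofuran-3(2H)-one | O=C1/C(=C/c2ccc(O)cc2)Oc2cc(OCc3ccccc3)cc(OCc3ccccc3)c12 | intermediate
9 | 4,6-bis(benzyloxy)-2-hydroxy-2-[hydroxy(4-hydroxyphenyl)methyl]benzofuran-3(2H)-one (racemic, hemiketal epimers) | OC(c1ccc(O)cc1)C1(O)Oc2cc(OCc3ccccc3)cc(OCc3ccccc3)c2C1=O | intermediate
10 | 4,6-bis(benzyloxy)-2-hydroxy-2-(4-hydroxybenzoyl)benzofuran-3(2H)-one (racemic) | O=C(c1ccc(O)cc1)C1(O)Oc2cc(OCc3ccccc3)cc(OCc3ccccc3)c2C1=O | intermediate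
11 | 1-[2,4-bis(benzyloxy)-6-hydroxyphenyl]-3-(4-hydroxyphenyl)propane-1,2,3-trione (not isolated) | O=C(C(=O)C(=O)c1ccc(O)cc1)c1c(O)cc(OCc2ccccc2)cc1OCc1ccccc1 | intermediate
12 | 5,7-bis(benzyloxy)-2-hydroxy-2-(4-hydroxyphenyl)chromane-3,4-dione (racemic, not isolated) | O=C1C(=O)C(O)(c2ccc(O)cc2)Oc2cc(OCc3ccccc3)cc(OCc3ccccc3)c12 | intermediate
13 | 5,7-bis(benzyloxy)-2-(4-oxocyclohexa-2,5-dien-1-ylidene)chromane-3,4-dione (not isolated) | O=C1C=CC(=C2Oc3cc(OCc4ccccc4)cc(OCc4ccccc4)c3C(=O)C2=O)C=C1 | intermediate
14 | (2R)-5,7-bis(benzyloxy)-2-(4-hydroxyphenyl)-2-(protected kaempferol-8-yl)chromane-3,4-dione, 7''-OH free (not isolated) | O=C1c2c(OCc6ccccc6)cc(OCc6ccccc6)cc2O[C@](c3ccc(O)cc3)(c3c(O)cc(OCc6ccccc6)c4c(=O)c(OC(=O)OCc6ccccc6)c(-c5ccc(OC(=O)OCc6ccccc6)cc5)oc34)C1=O | intermediate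
15 | (2R,3S)-protected biflavonoid: 5,7,5''-tri-O-benzyl, 3'',4'''-bis-O-(benzyloxycarbonyl), 3-OH and 4'-OH free | O=C1c2c(OCc6ccccc6)cc(OCc6ccccc6)cc2O[C@]2(c3ccc(O)cc3)c3c(cc(OCc6ccccc6)c4c(=O)c(OC(=O)OCc6ccccc6)c(-c5ccc(OC(=O)OCc6ccccc6)cc5)oc34)O[C@]12O | intermediate
16 | CNP0314633.1, (2R,3S) | O=C1c2c(O)cc(O)cc2O[C@]2(c3ccc(O)cc3)c3c(cc(O)c4c(=O)c(O)c(-c5ccc(O)cc5)oc34)O[C@]12O | target

Total step count: 9
Longest linear sequence: 6 steps (5 → 6 → 8 → 9 → 10 → 15 → 16)

Steps most likely to fail

Step 8 (proposed new method).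
- **What may go wrong:** the phenol may attack the central carbonyl (C-3) of 11 or 12, directly or after O-7'' addition at C-2, instead of adding at C-2 of 13. The five-ring hemiketal may return to 12 too slowly. Facial selectivity may be poor.
- **Fallback (known chemistry, from 4 back to 15):** a second portion of 4 is benzylated at O-7 under Mitsunobu conditions to 5,7-di-O-benzyl-3,4'-bis-O-(benzyloxycarbonyl)kaempferol F1. Aminolysis with n-BuNH2 in THF frees 5,7-di-O-benzylkaempferol F2. Silver(I) oxide oxidation of F2 in the presence of 4 generates 13 under neutral conditions and should give the racemic cis-fused protected biflavonoid F3. This is oxidative phenol coupling through the flavonol quinone methide, the reaction type used for flavonol dimers and flavonolignans. Preparative chromatography on a chiral stationary phase then separates 15 from its (2S,3R) enantiomer F4.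

Step 6.
- **What may go wrong:** osmylation of the push–pull alkene may be slow. The diol may undergo retro-aldol cleavage or dehydrative rearrangement during isolation.
- **Fallback (from 6 back to 10):** condensation and oxidation are replaced by acylation and hydroxylation.
  - Soft enolisation of 6 (MgBr2·OEt2, i-Pr2NEt) and C-acylation with 4-acetoxybenzoyl chloride gives 2-(4-acetoxybenzoyl)-4,6-bis(benzyloxy)benzofuran-3-ol F5.
  - α-Hydroxylation of this β-dicarbonyl with dimethyldioxirane gives 2-(4-acetoxybenzoyl)-4,6-bis(benzyloxy)-2-hydroxybenzofuran-3(2H)-one F6.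
  - Thiolysis of the activated aryl acetate (PhSH, imidazole, NMP) returns to 10.

Step 9.
- **What may go wrong:** the doubly benzylic C-2–O-1 bond may be hydrogenolysed, or the C-4 ketone over-reduced, before the last benzyl group is lost.
- **Fallback (from 15 to 16):** reductive cleavage is replaced by a two-stage non-reductive deprotection. Prolonged thiolysis (PhSH, imidazole, NMP) removes both carbonates to give the (2R,3S)-5,7,5''-tri-O-benzyl ether of the target F7. BCl3 with pentamethylbenzene as cation scavenger (CH2Cl2, −78 °C) then cleaves the three benzyl ethers.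

Further compounds
F1 | step 8 | 5,7-di-O-benzyl-3,4'-bis-O-(benzyloxycarbonyl)kaempferol | O=c1c(OC(=O)OCc2ccccc2)c(-c2ccc(OC(=O)OCc3ccccc3)cc2)oc2cc(OCc3ccccc3)cc(OCc3ccccc3)c12
F2 | step 8 | 5,7-di-O-benzylkaempferol | O=c1c(O)c(-c2ccc(O)cc2)oc2cc(OCc3ccccc3)cc(OCc3ccccc3)c12
F3 | step 8 | racemic cis-fused protected biflavonoid (racemate of 15) | O=C1c2c(OCc6ccccc6)cc(OCc6ccccc6)cc2OC2(c3ccc(O)cc3)c3c(cc(OCc6ccccc6)c4c(=O)c(OC(=O)OCc6ccccc6)c(-c5ccc(OC(=O)OCc6ccccc6)cc5)oc34)OC12O
F4 | step 8 | (2S,3R) enantiomer of 15 | O=C1c2c(OCc6ccccc6)cc(OCc6ccccc6)cc2O[C@@]2(c3ccc(O)cc3)c3c(cc(OCc6ccccc6)c4c(=O)c(OC(=O)OCc6ccccc6)c(-c5ccc(OC(=O)OCc6ccccc6)cc5)oc34)O[C@@]12O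
F5 | step 6 | 2-(4-acetoxybenzoyl)-4,6-bis(benzyloxy)benzofuran-3-ol | CC(=O)Oc1ccc(cc1)C(=O)c1oc2cc(OCc3ccccc3)cc(OCc3ccccc3)c2c1O
F6 | step 6 | 2-(4-acetoxybenzoyl)-4,6-bis(benzyloxy)-2-hydroxybenzofuran-3(2H)-one (racemic) | CC(=O)Oc1ccc(cc1)C(=O)C1(O)Oc2cc(OCc3ccccc3)cc(OCc3ccccc3)c2C1=O
F7 | step 9 | (2R,3S)-5,7,5''-tri-O-benzyl ether of the target | O=C1c2c(OCc6ccccc6)cc(OCc6ccccc6)cc2O[C@]2(c3ccc(O)cc3)c3c(cc(OCc6ccccc6)c4c(=O)c(O)c(-c5ccc(O)cc5)oc34)O[C@]12O
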